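## The problem

6,8-Diprenyleriodictyol (11) is a flavanone. Ring A is a fully substituted phloroglucinol ring (oxygen on C5, C7 and C8a, prenyl groups on C6 and C8, the acyl carbon on C4a). It is fused to the dihydropyranone ring C, which carries the catechol ring B at C2.

The only stereocentre is C2 (S). It is benzylic and lies β to the C4 ketone, with the ring oxygen O1 as a potential leaving group. Base, and more slowly hot acid, can therefore open ring C to the 2'-hydroxychalcone and close it again without facial bias. Nothing else in the molecule can restore the configuration, so C2 must either be made late under catalyst control or be bought and kept away from enolising conditions.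

The prenyl groups sit ortho to free phenols and cyclise to 2,2-dimethylchromans under strong acid. The catechol is easily oxidised, and the prenyl double bonds rule out hydrogenolytic deprotection. Direct C-prenylation of ring A is no answer, because this ambident, very nucleophilic ring gives O-alkyl, mono-C-alkyl and dearomatised gem-dialkyl products side by side. Four phenols of different character must also be told apart: the catechol pair, the acidic 7-OH, and the 5-OH that is hydrogen-bonded to the C4 carbonyl.

The feature that opens a way is positional. Each prenylated carbon is ortho to a ring A oxygen (C6 to O5, C8 to O7), and the other ortho position of O5, C4a, is blocked. Each C–C bond can therefore be delivered intramolecularly from an allyl ether on oxygen, and a 1,1-dimethylallyl ether arrives, after allylic inversion, as the linear prenyl chain.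

## Retrosynthesis

**11 ⇒ 10.** The last operation should only release the catechol. In 10 the 3'- and 4'-oxygens are tied together as a diphenylmethylene ketal. This group selects the catechol over the ring A phenols in one operation and survives base, semi-hydrogenation and heat. It falls to weak aqueous acid, not to hydrogenolysis or strong acid, both of which the prenyl groups would not tolerate. The forward step must hydrolyse the ketal without protonating the trisubstituted olefins.

**10 ⇒ 6.** The bonds C6–C1'' and C8–C1''' are cut together, each back to a 1,1-dimethylallyl ether on the neighbouring oxygen (O5 and O7). Compared with Friedel–Crafts prenylation or cross-coupling on a halogenated hexasubstituted ring, this cut turns two difficult C-alkylations into O-alkylations and makes the site of attack a matter of ring geometry. Precursor 6 has an unsubstituted C6 and C8 and no free ring A phenol. The forward reaction is a double aromatic Claisen rearrangement that passes through dienone 7, the monoprenyl phenol 8 and dienone 9. It must run in the right order, in neutral medium, so that ring C and C2 are untouched.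

**6 ⇒ 5.** A tertiary allyl aryl ether cannot be made by direct displacement. Each vinyl group of 6 is therefore traced back to an ethynyl group in the bis(1,1-dimethylpropargyl) ether 5. The forward step is a partial hydrogenation that must stop at the alkene and leave the aryl ketone and the ketal alone.

**5 ⇒ 3 + 4.** The two O–C bonds are cut to the diol 3 and two equivalents of the commercial tertiary propargyl chloride 4. Copper-catalysed propargylic substitution is the established way to put a tertiary propargyl group on a phenol. The forward reaction is asked to alkylate the chelated 5-OH as well as the 7-OH, and to do so without opening ring C. This is the most demanding of the supporting steps.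

**3 ⇒ 1 + 2.** The ketal carbon is cut from the catechol, leading to natural (S)-eriodictyol (1) and dichlorodiphenylmethane (2). Compound 1 already holds the complete flavanone skeleton and the C2 configuration. The synthesis therefore creates no stereocentre and only has to preserve one.

## Roads not taken

**Alternative 1: enol ether ring-closing metathesis at C3–C4.** Ring C would be cut at C3–C4. The diene A2 is an (S)-1-arylallyl aryl ether whose ring A already carries both prenyl groups, with the four phenols as methoxymethyl ethers. The second-generation Grubbs catalyst would join its vinyl group on the future C2 with the α-silyloxystyrene on the future C4a, closing ring C as the silyl enol ether A1. Hydrolysis and removal of the acetal groups would give 11.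
- Merits: ring C closes under neutral conditions. The prenyl positions are fixed on an early ring A building block. C2 comes from an asymmetric etherification and not from nature. In regiochemical certainty and in independence from the optical purity of a natural product this road is better than the chosen one.
- Weak points: A2 holds four olefins. The vinyl group can equally reach the C8 prenyl group, which is ortho to the same ether oxygen. That closure gives a seven-membered ring and should compete with the slower reaction at the hindered, electron-rich enol ether.
- The etherification must join a di-ortho-substituted phenol to a secondary benzylic, allylic carbon with control of branch selectivity and configuration.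
- Four acetals must be removed by acid next to two prenyl groups, and the route runs well beyond ten steps.
- Comparison: the chosen plan sets against this a five-step sequence from 1 and a rearrangement in which all but one order of events lead to 10.

**Alternative 2: Petasis–Ferrier reorganisation at C2–C3.** The cut is at C2–C3. The racemic 2-aryl-4-methylene-1,3-benzodioxine A4 (all phenols silylated) would be ionised at its acetal carbon by a chiral BINOL-derived N-triflylphosphoramide. The enol carbon would recombine with the aryloxy-stabilised cation inside the chiral ion pair to give the flavanone A3, and fluoride would then release 11.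
- Merits: a racemic precursor converges on one enantiomer, and the stereocentre is formed in the ring-forming step by a catalyst. Where the enantiomeric purity of 1 is in doubt, this is the better answer.
- Weak points: enantiocontrol over a free oxocarbenium/enol pair of this aryl type is unproven.
- The strong Brønsted acid meets two prenyl olefins and four aryl silyl ethers.
- The product flavanone can lose its configuration by acid-mediated reopening under the same catalyst.
- A4 requires methylenation of a hindered benzodioxinone.
- Comparison: the chosen plan uses only known reaction types and never exposes the prenyl groups to a strong acid.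

**Alternative 3: ring A grown onto a chiral dihydropyranone.** The cut is at C4a–C5. The (S)-2-aryl-2,3-dihydropyran-4-one A6 carries on its future C8a a doubly prenylated β-keto ester chain. With Mg(OMe)2, its α-carbon (future C4a) would attack the methyl ester, and enolisation would give the ring A phloroglucinol A5. Acid would then remove the two methoxymethyl groups.
- Merits: the prenyl groups sit on defined carbons of an open chain, so no regiochemical question arises. Only the catechol needs protection. Ring A forms in a polyketide-like way.
- Weak points: A6 is a long, retro-Claisen-prone tricarbonyl chain that must be C-alkylated twice.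
- The chiral pyranone needs its own asymmetric synthesis.
- The ring closure is basic, and A5 is a flavanone with the same tendency to reopen that the chosen route avoids.
- The last step again needs acid beside the prenyl groups.
- Comparison: the route is much longer than five steps. Its certainty of prenyl placement is matched in the chosen plan by the geometric constraints of the Claisen rearrangement.

Key step: step 4

Assumption: commercial natural (S)-eriodictyol (1) is taken to be of high enantiomeric purity. C2 would be checked by chiral HPLC after steps 1 and 2, the two operations that expose ring C to acid or base.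

## Route

Step 1
Reactants: 1 (S)-eriodictyol; 2 dichlorodiphenylmethane
Product: 3 (S)-eriodictyol 3',4'-diphenylmethylene ketal
Conditions: Ph2CCl2 (1.5 equiv), Ph2O, 175 °C, 30 min, N2 sweep
Reagents that add atoms: dichlorodiphenylmethane, ClC(Cl)(c1ccccc1)c1ccccc1
Why: Ketalisation of a catechol with a gem-dichloride; only the vicinal ring B hydroxyls can close a five-membered 1,3-benzodioxole, so adducts at the 5- or 7-OH revert on work-up. The base-free thermal protocol is the standard way to single out the catechol of polyhydroxyflavonoids and avoids the alkaline conditions that open ring C; the HCl formed is swept out to limit acid contact with C2.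

Step 2
Reactants: 3 (S)-eriodictyol 3',4'-diphenylmethylene ketal; 4 3-chloro-3-methylbut-1-yne
Product: 5 (S)-5,7-bis-O-(2-methylbut-3-yn-2-yl)eriodictyol 3',4'-diphenylmethylene ketal
Conditions: 4 (5 equiv) and DBU (5 equiv) added in portions, CuCl2·2H2O (5 mol %), MeCN, 0 °C → rt, Ar
Reagents that add atoms: 3-chloro-3-methylbut-1-yne, CC(C)(Cl)C#C
Why: Copper-catalysed propargylic etherification of phenols (CuCl2 is a divalent copper precatalyst; the electrophile is a copper acetylide/allenylidene attacked at the tertiary carbon), the standard route to aryl 1,1-dimethylpropargyl ethers, which works well for electron-poor, ortho-acyl phenoxides. The acidic 7-OH should react at 0 °C and the chelated 5-OH at room temperature; the intermediate phenoxides are conjugated to C4=O and lower the acidity of C3–H, and portionwise addition keeps free amidine low once both oxygens are capped, which protects C2.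

Step 3
Reactants: 5 (S)-5,7-bis-O-(2-methylbut-3-yn-2-yl)eriodictyol 3',4'-diphenylmethylene ketal
Product: 6 (S)-5,7-bis-O-(1,1-dimethylallyl)eriodictyol 3',4'-diphenylmethylene ketal
Conditions: H2 (1 atm), 5% Pd/CaCO3 poisoned with Pb(OAc)2, quinoline, EtOAc, 0 °C → rt; filtered through basic Al2O3, used at once
Reagents that add atoms: none
Why: Lindlar-type partial hydrogenation of terminal alkynes over lead-poisoned palladium stops at the alkene; the aryl ketone, the diaryl ketal and the benzylic C2–O bond are not reduced under these conditions. Any early onset of the rearrangement of the strained O5 ether only advances material towards step 4.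

Step 4
Reactants: 6 (S)-5,7-bis-O-(1,1-dimethylallyl)eriodictyol 3',4'-diphenylmethylene ketal
Product: 10 (S)-6,8-diprenyleriodictyol 3',4'-diphenylmethylene ketal, via first dienone 7 (not isolated), via monoprenyl phenol 8 (not isolated), via second dienone 9 (not isolated)
Conditions: Eu(fod)3 (10 mol %; fod = 6,6,7,7,8,8,8-heptafluoro-2,2-dimethyloctane-3,5-dionate), PhMe (0.02 M, degassed), 60 °C, then 105 °C
Reagents that add atoms: none
Why: Each aryl 1,1-dimethylallyl ether undergoes a concerted, chair-like [3,3]-sigmatropic shift (aromatic Claisen rearrangement) in which the terminal CH2 bonds to the ortho ring carbon as the O–CMe2 bond breaks, and the cyclohexadienone then enolises to the phenol; the closest known reaction is the thermal or Eu(fod)3-promoted conversion of aryl 1,1-dimethylallyl ethers into ortho-prenylphenols and of 5-O-allyl flavanone ethers into C-allyl flavanones. The europium chelate (trivalent europium) binds the C4 carbonyl and O5, and the peri carbonyl compresses the tertiary ether on O5, so this ether should move first at about 60 °C; its only open ortho position is C6 because C4a carries the acyl carbon, giving 7 and then the chelated phenol 8. With C6 filled, the O7 ether can end productively only at C8, since a shift to C6 gives a non-enolisable dienone that reverts, so warming to about 105 °C should give 9 and then 10. Should the O7 ether move first, C8 is still favoured, because C6 lies between two tertiary alkoxy groups while the second neighbour of C8 is the tied-back ring oxygen; only the order O7→C6 followed by O5→C6 and a Cope shift would place the allyl unit on C8 in the inverted sense, and the chelation-controlled order is meant to exclude it. No ring is closed and no stereocentre is created; the sp3 centres at C6 in 7 and at C8 in 9 vanish on enolisation. C2 is untouched because the medium is neutral and aprotic and offers no base for a retro-oxa-Michael opening of ring C. Toluene, high dilution and acid-free glassware are chosen to suppress ionisation of the tertiary ethers.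

Step 5
Reactants: 10 (S)-6,8-diprenyleriodictyol 3',4'-diphenylmethylene ketal
Product: 11 6,8-diprenyleriodictyol
Conditions: AcOH/H2O (4:1), 90 °C, Ar, stopped at full conversion
Reagents that add atoms: none
Why: Acid-catalysed ketal hydrolysis: protonation of a dioxole oxygen and ring opening give a diphenyl- and oxygen-stabilised cation that water captures and expels as the diaryl ketone. This ionisation is far easier than protonation of a trisubstituted olefin by acetic acid, so the prenyl groups should survive, and weak acid does not open ring C, so C2 is retained.

## Compound list

1 | (S)-eriodictyol, (2S)-2-(3,4-dihydroxyphenyl)-5,7-dihydroxychroman-4-one | O=C1C[C@@H](c2ccc(O)c(O)c2)Oc2cc(O)cc(O)c21 | starting material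
2 | dichlorodiphenylmethane | ClC(Cl)(c1ccccc1)c1ccccc1 | starting material
3 | (S)-eriodictyol 3',4'-diphenylmethylene ketal, (2S)-2-(2,2-diphenyl-1,3-benzodioxol-5-yl)-5,7-dihydroxychroman-4-one | O=C1C[C@@H](c2ccc3OC(c4ccccc4)(c4ccccc4)Oc3c2)Oc2cc(O)cc(O)c21 | intermediate
4 | 3-chloro-3-methylbut-1-yne | CC(C)(Cl)C#C | starting material
5 | (2S)-2-(2,2-diphenyl-1,3-benzodioxol-5-yl)-5,7-bis[(2-methylbut-3-yn-2-yl)oxy]chroman-4-one | C#CC(C)(C)Oc1cc2c(c(OC(C)(C)C#C)c1)C(=O)C[C@@H](c1ccc3OC(c4ccccc4)(c4ccccc4)Oc3c1)O2 | intermediate
6 | (2S)-2-(2,2-diphenyl-1,3-benzodioxol-5-yl)-5,7-bis[(2-methylbut-3-en-2-yl)oxy]chroman-4-one | C=CC(C)(C)Oc1cc2c(c(OC(C)(C)C=C)c1)C(=O)C[C@@H](c1ccc3OC(c4ccccc4)(c4ccccc4)Oc3c1)O2 | intermediate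
7 | (2S)-2-(2,2-diphenyl-1,3-benzodioxol-5-yl)-7-[(2-methylbut-3-en-2-yl)oxy]-6-(3-methylbut-2-en-1-yl)-2,3-dihydro-4H-chromene-4,5(6H)-dione (C6 epimers, transient) | O=C1C[C@@H](c2ccc3OC(c4ccccc4)(c4ccccc4)Oc3c2)OC2=C1C(=O)C(CC=C(C)C)C(OC(C)(C)C=C)=C2 | intermediate
8 | (2S)-2-(2,2-diphenyl-1,3-benzodioxol-5-yl)-5-hydroxy-7-[(2-methylbut-3-en-2-yl)oxy]-6-(3-methylbut-2-en-1-yl)chroman-4-one | CC(C)=CCc1c(OC(C)(C)C=C)cc2c(c1O)C(=O)C[C@@H](c1ccc3OC(c4ccccc4)(c4ccccc4)Oc3c1)O2 | intermediate
9 | (2S)-2-(2,2-diphenyl-1,3-benzodioxol-5-yl)-5-hydroxy-6,8-bis(3-methylbut-2-en-1-yl)-2,3-dihydro-4H-chromene-4,7(8H)-dione (C8 epimers, transient) | O=C1C[C@@H](c2ccc3OC(c4ccccc4)(c4ccccc4)Oc3c2)OC2=C1C(O)=C(CC=C(C)C)C(=O)C2CC=C(C)C | intermediate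
10 | (S)-6,8-diprenyleriodictyol 3',4'-diphenylmethylene ketal, (2S)-2-(2,2-diphenyl-1,3-benzodioxol-5-yl)-5,7-dihydroxy-6,8-bis(3-methylbut-2-en-1-yl)chroman-4-one | CC(C)=CCc1c(O)c(CC=C(C)C)c2c(c1O)C(=O)C[C@@H](c1ccc3OC(c4ccccc4)(c4ccccc4)Oc3c1)O2 | intermediate
11 | 6,8-diprenyleriodictyol, (2S)-2-(3,4-dihydroxyphenyl)-5,7-dihydroxy-6,8-bis(3-methylbut-2-en-1-yl)chroman-4-one | CC(C)=CCc1c(O)c(CC=C(C)C)c2c(c1O)C(=O)C[C@@H](c1ccc(O)c(O)c1)O2 | target

## Step count and risks

Total step count: 5. Longest linear sequence: 5 steps (1 → 3 → 5 → 6 → 10 → 11).

**Step 4 (key step).**
- What may go wrong: a crossed order of the two shifts (O7 ether to C6 first, then the O5 ether to the occupied C6 and a Cope shift), which would deliver the allyl unit to C8 in the inverted, 1,1-dimethylallyl sense.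
- Also possible: ionisation of the tertiary ethers, with loss of isoprene or collapse to the linear O-prenyl ether before rearrangement.
- Fallback (from 3, returning at 10): both ring A hydroxyls of 3 would be allylated under Mitsunobu conditions (allyl alcohol, PPh3, diisopropyl azodicarboxylate, THF). This reaction is known to engage the chelated 5-OH of flavanones and uses no base. It would give (2S)-5,7-bis(allyloxy)-2-(2,2-diphenyl-1,3-benzodioxol-5-yl)chroman-4-one F1.
- Heating F1 with Eu(fod)3 in 1,2-dichlorobenzene (about 80 °C for the O5 ether, then 170–180 °C for the O7 ether) would give (2S)-6,8-diallyl-2-(2,2-diphenyl-1,3-benzodioxol-5-yl)-5,7-dihydroxychroman-4-one F2. With an unsubstituted allyl group every sequence of Claisen and Cope shifts ends in the same product, so the order of events no longer matters.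
- Cross-metathesis of F2 with excess 2-methylbut-2-ene and the second-generation Grubbs catalyst (CH2Cl2, 40 °C) would convert both allyl groups into prenyl groups and give 10.
- The price is two more steps, a much hotter rearrangement and a ruthenium step.

**Step 2.**
- What may go wrong: incomplete etherification at the hydrogen-bonded, peri-hindered O5, so that the reaction stalls after the first alkylation.
- Also possible: amidine-mediated retro-oxa-Michael opening and reclosure of ring C, which would erode the configuration at C2.
- Fallback (from 3, returning at 6): palladium-catalysed decarboxylative O-allylation. tert-Butyl 2-methylbut-3-en-2-yl carbonate F3, made from 2-methylbut-3-en-2-ol and di-tert-butyl dicarbonate, would be reacted with 3 and Pd(PPh3)4 (zerovalent palladium, 5–10 mol %) in THF at 0 °C.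
- The phenoxide attacks the π-(1,1-dimethylallyl)palladium cation at its tertiary terminus under kinetic control. The only base is the tert-butoxide released one equivalent at a time. Compound 6 is reached directly, without the alkyne stage and step 3.
- The reaction would be stopped early to prevent re-ionisation of the O5 ether and drift to the linear ether.
- If O5 resists tertiary alkylation by either method, the allyl/cross-metathesis detour described under step 4 takes over, since it needs only a primary alcohol at that oxygen.

**Step 5.**
- What may go wrong: acid-promoted cyclisation of a prenyl group onto a neighbouring phenol (chroman formation) competing with ketal hydrolysis. Slow hydrolysis would force longer heating and make this worse.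
- Fallback (from 5, returning at 11): the acid step is moved ahead of the prenyl groups. Hydrolysis of 5 in the same aqueous acetic acid would give (2S)-2-(3,4-dihydroxyphenyl)-5,7-bis[(2-methylbut-3-yn-2-yl)oxy]chroman-4-one F4. Tertiary propargyl ethers ionise far less readily than tertiary allyl ethers or prenyl arenes.
- Semi-hydrogenation as in step 3 would give (2S)-2-(3,4-dihydroxyphenyl)-5,7-bis[(2-methylbut-3-en-2-yl)oxy]chroman-4-one F5.
- Heating F5 in toluene at 105–110 °C, without the europium chelate (which the free catechol would bind), would effect the double Claisen rearrangement and give 11 directly. The last step would then be neutral and thermal.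

## Further compounds

F1 | step 4 | (2S)-5,7-bis(allyloxy)-2-(2,2-diphenyl-1,3-benzodioxol-5-yl)chroman-4-one | C=CCOc1cc2c(c(OCC=C)c1)C(=O)C[C@@H](c1ccc3OC(c4ccccc4)(c4ccccc4)Oc3c1)O2
F2 | step 4 | (2S)-6,8-diallyl-2-(2,2-diphenyl-1,3-benzodioxol-5-yl)-5,7-dihydroxychroman-4-one | C=CCc1c(O)c(CC=C)c2c(c1O)C(=O)C[C@@H](c1ccc3OC(c4ccccc4)(c4ccccc4)Oc3c1)O2
F3 | step 2 | tert-butyl 2-methylbut-3-en-2-yl carbonate | C=CC(C)(C)OC(=O)OC(C)(C)C
F4 | step 5 | (2S)-2-(3,4-dihydroxyphenyl)-5,7-bis[(2-methylbut-3-yn-2-yl)oxy]chroman-4-one | C#CC(C)(C)Oc1cc2c(c(OC(C)(C)C#C)c1)C(=O)C[C@@H](c1ccc(O)c(O)c1)O2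
F5 | step 5 | (2S)-2-(3,4-dihydroxyphenyl)-5,7-bis[(2-methylbut-3-en-2-yl)oxy]chroman-4-one | C=CC(C)(C)Oc1cc2c(c(OC(C)(C)C=C)c1)C(=O)C[C@@H](c1ccc(O)c(O)c1)O2
A1 | alternative 1 | (S)-4-(tert-butyldimethylsilyloxy)-2-[3,4-bis(methoxymethoxy)phenyl]-5,7-bis(methoxymethoxy)-6,8-diprenyl-2H-chromene | CC(C)=CCc1c(OCOC)c(CC=C(C)C)c2c(c1OCOC)C(O[Si](C)(C)C(C)(C)C)=C[C@@H](c1ccc(OCOC)c(OCOC)c1)O2
A2 | alternative 1 | (S)-1-[3,4-bis(methoxymethoxy)phenyl]allyl 2-[1-(tert-butyldimethylsilyloxy)vinyl]-3,5-bis(methoxymethoxy)-4,6-diprenylphenyl ether | C=C[C@@H](c1ccc(OCOC)c(OCOC)c1)Oc1c(CC=C(C)C)c(OCOC)c(CC=C(C)C)c(OCOC)c1C(=C)O[Si](C)(C)C(C)(C)C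
A3 | alternative 2 | (S)-5,7,3',4'-tetrakis(tert-butyldimethylsilyl)-6,8-diprenyleriodictyol | CC(C)=CCc1c(O[Si](C)(C)C(C)(C)C)c(CC=C(C)C)c2c(c1O[Si](C)(C)C(C)(C)C)C(=O)C[C@@H](c1ccc(O[Si](C)(C)C(C)(C)C)c(O[Si](C)(C)C(C)(C)C)c1)O2
A4 | alternative 2 | racemic 2-[3,4-bis(tert-butyldimethylsilyloxy)phenyl]-5,7-bis(tert-butyldimethylsilyloxy)-4-methylene-6,8-diprenyl-4H-1,3-benzodioxine | C=C1OC(c2ccc(O[Si](C)(C)C(C)(C)C)c(O[Si](C)(C)C(C)(C)C)c2)Oc2c(CC=C(C)C)c(O[Si](C)(C)C(C)(C)C)c(CC=C(C)C)c(O[Si](C)(C)C(C)(C)C)c21
A5 | alternative 3 | (S)-3',4'-bis(methoxymethyl)-6,8-diprenyleriodictyol | CC(C)=CCc1c(O)c(CC=C(C)C)c2c(c1O)C(=O)C[C@@H](c1ccc(OCOC)c(OCOC)c1)O2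
A6 | alternative 3 | methyl 4-{(2S)-2-[3,4-bis(methoxymethoxy)phenyl]-4-oxo-3,4-dihydro-2H-pyran-6-yl}-3-oxo-2,4-diprenylbutanoate | COC(=O)C(CC=C(C)C)C(=O)C(CC=C(C)C)C1=CC(=O)C[C@@H](c2ccc(OCOC)c(OCOC)c2)O1
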